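**Retrosynthetic overview**

1. Side chain numbered O–C1'H2–C2'H=C3'(Me)–C4'H(OH)–C5'H=C6'H–C7'(Me)2–OOH; the last step only unmasks the C7' hydroperoxide from a 2-methoxyprop-2-yl peroxyketal.
2. Key disconnection C4'–C5': an α-methyl enal (coumarin–O–C1'H2–C2'H=C3'(Me)–C4'HO) plus an (E)-alkenylzinc made from the terminal alkyne HC≡C–C(Me)2–OO–C(Me)2OMe; one catalytic asymmetric addition forms the bond, the 4'R centre and the whole C10 chain with the O–O bond already in place.
3. Enabling feature: C4' is a secondary carbinol carbon between two alkenes (C2'=C3' and trans-C5'=C6'), so it maps onto the carbonyl of an α-branched enal, and C5'=C6' maps onto a syn-hydrometalated terminal alkyne. C7' is fully substituted, so the O–O bond lies between two quaternary carbons, has no α-H and is shielded from organozinc attack.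
4. Enal: O4-prenylation of 4-hydroxy-5-methylcoumarin (Mitsunobu), then SeO2 oxidation of the E-methyl group. Alkyne: perhydrolysis of 2-methylbut-3-yn-2-ol, then ketalisation with 2-methoxypropene.
5. Ring formation: only the pyranone ring of the coumarin is built (step 1, onto the preformed benzene ring); no ring is formed or opened afterwards.

Key step: step 6

Remark on the chemistry: the facial sense established for the (−)-enantiomer of morpholinoisoborneol (Si-face delivery to RCHO) is assumed to be mirrored by (+)-MIB on enal 5, which gives 4'R. Hydroperoxide 7 is a low-molecular-weight peroxide and should be handled only in solution behind a shield.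

**Route**

Step 1
Reactants: 1 1-(2-hydroxy-6-methylphenyl)ethan-1-one
Product: 2 4-hydroxy-5-methyl-2H-chromen-2-one
Conditions: NaH (4 equiv), (EtO)2CO (3 equiv), toluene, 110 °C; then 1 M HCl
Reagents that add atoms: diethyl carbonate, CCOC(=O)OCC
Why: Claisen-type C-acylation of the methyl ketone enolate by diethyl carbonate followed by lactonisation onto the phenoxide is the standard entry to 4-hydroxycoumarins and should close the pyranone ring (C-2 and its carbonyl oxygen come from the carbonate).

Step 2
Reactants: 2 4-hydroxy-5-methyl-2H-chromen-2-one; 3 3-methylbut-2-en-1-ol (prenol)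
Product: 4 5-methyl-4-[(3-methylbut-2-en-1-yl)oxy]-2H-chromen-2-one
Conditions: PPh3, DIAD, THF, 0 °C → rt
Reagents that add atoms: none
Why: Mitsunobu reaction of the acidic vinylogous acid (pKa about 4) with the primary allylic alcohol should give SN2 O-alkylation at O-4 and avoid the C-3 alkylation that prenyl halides and base tend to give.

Step 3
Reactants: 4 5-methyl-4-[(3-methylbut-2-en-1-yl)oxy]-2H-chromen-2-one
Product: 5 (2E)-2-methyl-4-[(5-methyl-2-oxo-2H-chromen-4-yl)oxy]but-2-enal
Conditions: SeO2 (1.1 equiv), 1,4-dioxane, 70 °C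
Reagents that add atoms: selenium dioxide, O=[Se]=O
Why: Riley allylic oxidation (ene reaction then [2,3]-sigmatropic shift) of a prenyl group should occur at the more substituted alkene terminus and selectively on the E-methyl group, which gives the (E)-α-methyl enal.

Step 4
Reactants: 6 2-methylbut-3-yn-2-ol
Product: 7 2-methylbut-3-yn-2-yl hydroperoxide
Conditions: 50% aq. H2O2 (excess), H2SO4, 0 → 5 °C; extracted into CH2Cl2 and kept in solution
Reagents that add atoms: hydrogen peroxide, OO
Why: acid-catalysed perhydrolysis (SN1 through the tertiary propargylic cation) is the established preparation of tertiary acetylenic hydroperoxides, and excess H2O2 should suppress formation of the symmetrical dialkyl peroxide.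

Step 5
Reactants: 7 2-methylbut-3-yn-2-yl hydroperoxide
Product: 8 3-[(2-methoxypropan-2-yl)peroxy]-3-methylbut-1-yne
Conditions: 2-methoxypropene (1.5 equiv), PPTS (5 mol%), CH2Cl2, 0 °C; Et3N quench
Reagents that add atoms: 2-methoxypropene, COC(C)=C
Why: acid-catalysed addition of the hydroperoxide O–H to the enol ether (peroxyketal formation) should mask the acidic OOH as a base- and nucleophile-stable monoperoxyketal that mild aqueous acid removes later.

Step 6
Reactants: 8 3-[(2-methoxypropan-2-yl)peroxy]-3-methylbut-1-yne; 5 (2E)-2-methyl-4-[(5-methyl-2-oxo-2H-chromen-4-yl)oxy]but-2-enal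
Product: 11 4-{[(2E,4R,5E)-4-hydroxy-7-[(2-methoxypropan-2-yl)peroxy]-3,7-dimethylocta-2,5-dien-1-yl]oxy}-5-methyl-2H-chromen-2-one, via alkenyl(dicyclohexyl)borane 9 (not isolated), via alkenyl(methyl)zinc 10 (not isolated)
Conditions: 8 (1.6 equiv), Cy2BH (1.6 equiv), toluene, 0 °C → rt; Me2Zn (1.7 equiv), −78 °C; (+)-MIB (5 mol%), then 5 (1.0 equiv), −20 → 0 °C; pH 7 buffer
Reagents that add atoms: none
Why: syn-hydroboration of the terminal alkyne of 8 by Cy2BH should place boron on the CH terminus (9) and fix the E geometry of C5'=C6'; boron-to-zinc exchange with Me2Zn then gives the (E)-alkenyl(methyl)zinc 10 with retention, and the zinc aminoalkoxide formed from (+)-MIB assembles 10 and the aldehyde of 5 in a dinuclear zinc transition state in which the alkenyl group, which transfers faster than methyl, is delivered to the carbonyl carbon to form C4'–C5'. The closest known reaction type is the amino-alcohol-catalysed asymmetric addition of alkenylzinc reagents (from alkyne hydroboration and B→Zn exchange) to aldehydes, for which α-branched enals are among the best substrates. No ring is closed. The only new stereocentre, C4', is set by the catalyst: (+)-MIB, the mirror image of the ligand that directs Si-face attack, should direct Re-face attack and give 4'R, while the trans C5'=C6' alkene follows from the syn-hydroboration. The step needs 1,2- over 1,4-addition (secured by the copper-free zinc reagent and the α-methyl group of the enal), alkenyl over methyl transfer, and survival of both the O–O bond and the 4-alkoxycoumarin. The O–O bond lies between two fully substituted carbons, which blocks SN2 attack at oxygen and leaves no α-hydrogen for base-induced fragmentation, and alkylzinc species do not add to lactones or vinylogous carbonates at or below 0 °C.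

Step 7
Reactants: 11 4-{[(2E,4R,5E)-4-hydroxy-7-[(2-methoxypropan-2-yl)peroxy]-3,7-dimethylocta-2,5-dien-1-yl]oxy}-5-methyl-2H-chromen-2-one
Product: 12 4-{[(2E,4R,5E)-7-hydroperoxy-4-hydroxy-3,7-dimethylocta-2,5-dien-1-yl]oxy}-5-methyl-2H-chromen-2-one
Conditions: AcOH/THF/H2O (4:2:1), rt
Reagents that add atoms: none
Why: acid-catalysed hydrolysis of the monoperoxyketal (loss of acetone and methanol) should release the tertiary hydroperoxide under conditions too mild to ionise the doubly allylic C4' carbinol, so the 4'R centre is untouched.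

**Compound list**

1 | 1-(2-hydroxy-6-methylphenyl)ethan-1-one (2'-hydroxy-6'-methylacetophenone) | CC(=O)c1c(C)cccc1O | starting material
2 | 4-hydroxy-5-methyl-2H-chromen-2-one (4-hydroxy-5-methylcoumarin) | Cc1cccc2oc(=O)cc(O)c12 | intermediate
3 | 3-methylbut-2-en-1-ol (prenol) | CC(C)=CCO | starting material
4 | 5-methyl-4-[(3-methylbut-2-en-1-yl)oxy]-2H-chromen-2-one | CC(C)=CCOc1cc(=O)oc2cccc(C)c12 | intermediate
5 | (2E)-2-methyl-4-[(5-methyl-2-oxo-2H-chromen-4-yl)oxy]but-2-enal | C/C(C=O)=C\COc1cc(=O)oc2cccc(C)c12 | intermediate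
6 | 2-methylbut-3-yn-2-ol | CC(C)(O)C#C | starting material
7 | 2-methylbut-3-yn-2-yl hydroperoxide | CC(C)(OO)C#C | intermediate
8 | 3-[(2-methoxypropan-2-yl)peroxy]-3-methylbut-1-yne | COC(C)(C)OOC(C)(C)C#C | intermediate
9 | dicyclohexyl{(1E)-3-[(2-methoxypropan-2-yl)peroxy]-3-methylbut-1-en-1-yl}borane | COC(C)(C)OOC(C)(C)/C=C/B(C1CCCCC1)C1CCCCC1 | intermediate
10 | {(1E)-3-[(2-methoxypropan-2-yl)peroxy]-3-methylbut-1-en-1-yl}(methyl)zinc | COC(C)(C)OOC(C)(C)/C=C/[Zn]C | intermediate
11 | 4-{[(2E,4R,5E)-4-hydroxy-7-[(2-methoxypropan-2-yl)peroxy]-3,7-dimethylocta-2,5-dien-1-yl]oxy}-5-methyl-2H-chromen-2-one | C/C(=C\COc1cc(=O)oc2cccc(C)c12)[C@H](O)/C=C/C(C)(C)OOC(C)(C)OC | intermediate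
12 | 4-{[(2E,4R,5E)-7-hydroperoxy-4-hydroxy-3,7-dimethylocta-2,5-dien-1-yl]oxy}-5-methyl-2H-chromen-2-one | C/C(=C\COc1cc(=O)oc2cccc(C)c12)[C@H](O)/C=C/C(C)(C)OO | target

**Totals**

Total step count: 7. Longest linear sequence: 5 steps (steps 1, 2, 3, 6, 7); the alkyne branch (steps 4, 5) joins at step 6.

**Steps most likely to fail**

Step 6. The O–O bond may be cleaved reductively by B–H or attacked by Zn–C species, the peroxyketal may be ionised by zinc Lewis acids, or an uncatalysed background addition promoted by the Lewis-basic coumarin may erode the enantioselectivity. The fallback sets out from 5 and comes back at 12, and installs the O–O bond only after the C–C bond. Commercial 2-methylbut-1-en-3-yne (C=C(C)C#C) would be hydroborated at the alkyne with Cy2BH to dicyclohexyl[(1E)-3-methylbuta-1,3-dien-1-yl]borane F1, exchanged with Me2Zn to methyl[(1E)-3-methylbuta-1,3-dien-1-yl]zinc F2, and added to 5 under the same (+)-MIB catalysis to give 4-{[(2E,4R,5E)-4-hydroxy-3,7-dimethylocta-2,5,7-trien-1-yl]oxy}-5-methyl-2H-chromen-2-one F3. Mukaiyama–Isayama silylperoxidation (Co(thd)2 cat., O2, Et3SiH, 1,2-dichloroethane, rt) would follow; hydrogen-atom transfer to the terminal CH2 of the isopropenyl group and O2 capture at the tertiary terminus of the allyl radical are expected, though capture at C5' is a possible competing pathway. This should give 4-{[(2E,4R,5E)-4-hydroxy-3,7-dimethyl-7-[(triethylsilyl)peroxy]octa-2,5-dien-1-yl]oxy}-5-methyl-2H-chromen-2-one F4, and buffered fluoride (TBAF/AcOH, THF, 0 °C) would release 12.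

Step 7. Acid may ionise the doubly allylic C4' carbinol (allylic transposition, loss of configuration) or trigger Hock-type cleavage of the tertiary allylic hydroperoxide during ketal hydrolysis. The fallback sets out from 7 and comes back at 12, and replaces the acid-labile ketal by a fluoride-labile silyl peroxide. Silylation of 7 (TBSCl, imidazole, DMF, 0 °C) would give tert-butyldimethyl[(2-methylbut-3-yn-2-yl)peroxy]silane F5. The sequence of step 6 would then pass through {(1E)-3-[(tert-butyldimethylsilyl)peroxy]-3-methylbut-1-en-1-yl}dicyclohexylborane F6 and {(1E)-3-[(tert-butyldimethylsilyl)peroxy]-3-methylbut-1-en-1-yl}(methyl)zinc F7 and, with 5, give 4-{[(2E,4R,5E)-7-[(tert-butyldimethylsilyl)peroxy]-4-hydroxy-3,7-dimethylocta-2,5-dien-1-yl]oxy}-5-methyl-2H-chromen-2-one F8. TBAF/AcOH or HF·pyridine (THF, 0 °C) would then give 12 without any cationic intermediate.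

Step 3. The oxidation may stall at the allylic alcohol or over-oxidise, and the acidic, warm medium may cleave the allylic aryl ether (the 4-coumarinyloxy group is a good leaving group) or induce a [3,3]-shift of the allyl vinyl ether unit. The fallback sets out from 2 and comes back at 5, and builds the enal by olefin metathesis instead of C–H oxidation. Mitsunobu reaction of 2 with allyl alcohol (PPh3, DIAD, THF) would give 5-methyl-4-(prop-2-en-1-yloxy)-2H-chromen-2-one F9, and cross-metathesis with excess methacrolein (Hoveyda–Grubbs second-generation catalyst, CH2Cl2, 40 °C) should give the (E)-α-methyl enal 5 directly.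

**Further compounds**

F1 | step 6 | dicyclohexyl[(1E)-3-methylbuta-1,3-dien-1-yl]borane | C=C(C)/C=C/B(C1CCCCC1)C1CCCCC1
F2 | step 6 | methyl[(1E)-3-methylbuta-1,3-dien-1-yl]zinc | C=C(C)/C=C/[Zn]C
F3 | step 6 | 4-{[(2E,4R,5E)-4-hydroxy-3,7-dimethylocta-2,5,7-trien-1-yl]oxy}-5-methyl-2H-chromen-2-one | C/C(=C\COc1cc(=O)oc2cccc(C)c12)[C@H](O)/C=C/C(C)=C
F4 | step 6 | 4-{[(2E,4R,5E)-4-hydroxy-3,7-dimethyl-7-[(triethylsilyl)peroxy]octa-2,5-dien-1-yl]oxy}-5-methyl-2H-chromen-2-one | C/C(=C\COc1cc(=O)oc2cccc(C)c12)[C@H](O)/C=C/C(C)(C)OO[Si](CC)(CC)CC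
F5 | step 7 | tert-butyldimethyl[(2-methylbut-3-yn-2-yl)peroxy]silane | C#CC(C)(C)OO[Si](C)(C)C(C)(C)C
F6 | step 7 | {(1E)-3-[(tert-butyldimethylsilyl)peroxy]-3-methylbut-1-en-1-yl}dicyclohexylborane | CC(C)(C)[Si](C)(C)OOC(C)(C)/C=C/B(C1CCCCC1)C1CCCCC1
F7 | step 7 | {(1E)-3-[(tert-butyldimethylsilyl)peroxy]-3-methylbut-1-en-1-yl}(methyl)zinc | CC(C)(C)[Si](C)(C)OOC(C)(C)/C=C/[Zn]C
F8 | step 7 | 4-{[(2E,4R,5E)-7-[(tert-butyldimethylsilyl)peroxy]-4-hydroxy-3,7-dimethylocta-2,5-dien-1-yl]oxy}-5-methyl-2H-chromen-2-one | C/C(=C\COc1cc(=O)oc2cccc(C)c12)[C@H](O)/C=C/C(C)(C)OO[Si](C)(C)C(C)(C)C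
F9 | step 3 | 5-methyl-4-(prop-2-en-1-yloxy)-2H-chromen-2-one | C=CCOc1cc(=O)oc2cccc(C)c12
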